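The data are calculated with made-up constants.

| flask | electrophile | nucleophile | temperature | remark | time |
|---|---|---|---|---|---|
| blue | 1.5 M | 0.53 M | 25 °C | run made earlier |  |
| amber | 1.5 M | 1.2 M | 36 °C | run made earlier |  |
| green | 0.90 M | 1.58 M | 25 °C | run made earlier |  |
| Sunday's | 1.5 M | 1.58 M | 20 °C |  | 20 h |
| Saturday's | 1.5 M | 3.00 M | 40 °C |  | 20 h |
| Thursday's | 1.5 M | 1.58 M | 40 °C |  | 20 h |
| Wednesday's | 0.80 M | 3.00 M | 40 °C |  | 20 h |
| Tuesday's | 1.5 M | 0.500 M | 20 °C |  | 20 h |

| run | time / h | product / % | electrophile / % |
|---|---|---|---|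
| blue | 2.00 | 1.9 | 93.9 |
| blue | 3.00 | 0.2 | 87.8 |
| blue | 6.00 | 2.0 | 80.0 |
| blue | 10.0 | 2.6 | 72.2 |
| blue | 20.0 | 6.8 | 56.2 |
| amber | 0.833 | 0 | 88.0 |
| amber | 1.50 | 1.6 | 82.4 |
| amber | 3.00 | 6.0 | 69.0 |
| amber | 5.00 | 7.5 | 54.7 |
| amber | 10.0 | 11.9 | 37.0 |
| green | 4.00 | 4.6 | 88.3 |
| green | 8.00 | 9.8 | 78.8 |
| green | 12.0 | 10.9 | 73.3 |
| green | 15.0 | 13.2 | 66.8 |
| green | 20.0 | 18.3 | 59.0 |

(readings scatter by 1 percentage point)

- percent here means electrophile units held: one homo dimer counts as two
- candidate steps: electrophile + nucleophile -> acid set free + product; 2 electrophile -> homo dimer; nucleophile + acid set free <-> protonated nucleophile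

- ranking by amount of product, in percent of the electrophile charged, from high to low, at 20 h (Sunday's / Saturday's / Thursday's / Wednesday's / Tuesday's)
- the amount of product, in percent of the electrophile charged of the flask you put first, at 20 h
- the amount of product, in percent of the electrophile charged of the flask you put last, at 20 h

1. I start with the easy step: electrophile that is neither left nor product sits in the homo dimer. That is 22.7% in the green run and 51.1% in the amber run, each at its last reading.

2. Let x be the fraction of electrophile left and n the nucleophile charge over the electrophile charge, held at its starting value. Product forms in proportion to x, the homo dimer to x squared, so product over dimer is σn/x. I call σ the selectivity factor. With x at its straight-line mean, the green run reads 0.365 and the amber run 0.199.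

3. Taking a constant factor per degree, σ is 0.160 at 40 °C and 0.481 at 20 °C. Then r = σn is the crossing fraction, the x at which both steps take electrophile equally. Below it, product leads. For Wednesday's, r is 0.600.

4. The clock is κct = ln[(x+r)/((1+r)x)]/r, with c the electrophile charge and κ the dimer constant. The green run reads κ = 0.0208 /M/h and the amber run 0.0880 /M/h. That extends to 0.149 /M/h at 40 °C and 0.0108 /M/h at 20 °C. So Wednesday's ends near x = 10.6%.

5. With the straight-line mean of x, Wednesday's product is 46.5%. That mean is the weak link: x falls along a curve. Integrating the split over the fall gives product = r ln[(1+r)/(r+x)], which is 49.1%.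

6. The same rule gives Saturday's 38.9%, Thursday's 23.9% and Sunday's 13.2%. Tuesday's, at its own 20 °C, takes σ = 0.481 and κ = 0.0108 /M/h, so Tuesday's gets 4.40%. I commit to that order, with Wednesday's ahead of them.

The forecast ranks the flasks as I do, Wednesday's > Saturday's > Thursday's > Sunday's > Tuesday's, with 47% for the first, lower than mine, and 4% for the last: “Dilute electrophile with excess nucleophile wins.”

The flasks give Wednesday's > Saturday's > Thursday's > Sunday's > Tuesday's.

    electrophile + nucleophile → acid set free + product (k = 7.60 × 10⁻⁶ /M/s, Ea = 64.0 kJ/mol)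
    2 electrophile → homo dimer (k = 1.80 × 10⁻⁵ /M/s, Ea = 91.0 kJ/mol)
    nucleophile + acid set free ⇌ protonated nucleophile, settled at all times (K = 9.90 /M, ΔH = −57.0 kJ/mol)
    (constants at 40 °C)

Wednesday's gives 50.7% and Tuesday's 3.79%. At 20.0 h, Wednesday's holds 36.9% as homo dimer beside that product. Now I use the crossing fraction on Wednesday's read at 5.0 h. My clock and rule, with r = 0.600, give 24.3% product by then. Electrophile in that reading stands at 47.9%, below the crossing. That reading holds 26.3% product.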